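## Retrosynthetic overview
1. Last operations: global O-debenzylation, preceded by Suzuki attachment of ring A with its E-alkene to a C6 chloride on the upper benzofuran.
2. C3(upper unit)–C6(lower unit) bond: decarboxylative sp3–sp2 coupling of upper 3-carboxylic acid 33 with lower aryl iodide 24. The lower 3-aryl ring enters the same way (18 + 21).
3. Each trans-2-aryl-2,3-dihydrobenzofuran-3-carboxylic acid: Evans syn-aldol of one common N-(arylacetyl)oxazolidinone 9 with an aryl aldehyde (C2–C3 bond, absolute configuration), then acid-mediated phenol O–C2 closure.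
4. Ring order: all benzene rings are bought. The lower dihydrofuran ring is closed first (step 7), then the upper dihydrofuran ring (step 17), then the two units are joined.
5. 9 comes from 5-chlororesorcinol by MOM protection, directed lithiation/ethylene oxide opening, oxidation and N-acylation.

Assumption: both dihydrobenzofurans are read from the SMILES as trans-(2S,3S) ("upper unit" carries the styryl group, "lower unit" the 2,4- and 3,5-dihydroxyphenyl rings); 1, 7, 10, 19, 25 and 35 are taken as catalogue chemicals.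

## Route

Step 1
Reactants: 1 5-chlorobenzene-1,3-diol
Product: 2 1-chloro-3,5-bis(methoxymethoxy)benzene
Conditions: MOMCl (2.5 equiv), i-Pr2NEt, CH2Cl2, 0 °C → rt
Reagents that add atoms: chloromethyl methyl ether (MOMCl), COCCl
Why: O-alkylation of both phenols gives the acetal ethers that direct the next lithiation and are acid-labile for the later ring closure.

Step 2
Reactants: 2 1-chloro-3,5-bis(methoxymethoxy)benzene
Product: 4 2-[4-chloro-2,6-bis(methoxymethoxy)phenyl]ethan-1-ol, via aryllithium 3 (not isolated)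
Conditions: n-BuLi, TMEDA, THF, −78 → 0 °C; ethylene oxide, −78 °C → rt; aq NH4Cl
Reagents that add atoms: ethylene oxide, C1CO1
Why: Directed ortho-metalation occurs at the CH flanked by the two MOM ethers (aryl chloride tolerated cold), and the aryllithium opens the epoxide.

Step 3
Reactants: 4 2-[4-chloro-2,6-bis(methoxymethoxy)phenyl]ethan-1-ol
Product: 6 [4-chloro-2,6-bis(methoxymethoxy)phenyl]acetic acid, via aldehyde 5 (not isolated)
Conditions: TEMPO (0.2 equiv), PhI(OAc)2 (2.5 equiv), MeCN/H2O, rt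
Reagents that add atoms: water, O
Why: Oxoammonium (TEMPO) oxidation takes the primary alcohol through the aldehyde hydrate to the acid under near-neutral conditions that spare the MOM ethers.

Step 4
Reactants: 6 [4-chloro-2,6-bis(methoxymethoxy)phenyl]acetic acid; 7 (4S)-4-benzyl-1,3-oxazolidin-2-one
Product: 9 (4S)-4-benzyl-3-{[4-chloro-2,6-bis(methoxymethoxy)phenyl]acetyl}-1,3-oxazolidin-2-one, via mixed pivalic anhydride 8 (not isolated)
Conditions: PivCl, Et3N, THF, −20 °C; then LiCl, 7, rt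
Reagents that add atoms: none
Why: Mixed-anhydride N-acylation of the Evans auxiliary, with attack at the less hindered arylacetyl carbonyl.

Step 5
Reactants: 9 (4S)-4-benzyl-3-{[4-chloro-2,6-bis(methoxymethoxy)phenyl]acetyl}-1,3-oxazolidin-2-one; 10 2,4-bis(benzyloxy)benzaldehyde
Product: 12 (4S)-4-benzyl-3-{(2S,3S)-3-[2,4-bis(benzyloxy)phenyl]-2-[4-chloro-2,6-bis(methoxymethoxy)phenyl]-3-hydroxypropanoyl}-1,3-oxazolidin-2-one, via dibutylboron Z-enolate 11 (not isolated)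
Conditions: Bu2BOTf, i-Pr2NEt, CH2Cl2, 0 °C; 10, −78 → 0 °C; then pH 7 buffer, MeOH, H2O2, 0 °C
Reagents that add atoms: none
Why: Intermolecular Evans boron aldol; the Z-enolate reacts through a closed Zimmerman–Traxler chair on the face away from the benzyl group, giving the syn-(2S,3S) adduct whose α-centre becomes ring C3 and later steers C2.

Step 6
Reactants: 12 aldol adduct
Product: 13 (1S,2R)-1-[2,4-bis(benzyloxy)phenyl]-2-[4-chloro-2,6-bis(methoxymethoxy)phenyl]propane-1,3-diol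
Conditions: LiBH4, MeOH (1.5 equiv), THF, 0 °C
Reagents that add atoms: none
Why: Reductive cleavage of the exocyclic imide carbonyl gives the primary alcohol and frees the auxiliary without touching either stereocentre (this also removes the retro-aldol and lactonisation risks of the acyl stage).

Step 7
Reactants: 13 (1S,2R)-diol
Product: 15 (2S,3R)-2-[2,4-bis(benzyloxy)phenyl]-6-chloro-3-(hydroxymethyl)-2,3-dihydro-1-benzofuran-4-ol, via MOM-free tetraol 14 (not isolated)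
Conditions: conc. HCl (5 equiv), MeOH/THF, 45 °C
Reagents that add atoms: none
Why: Acidic acetal cleavage frees the two equivalent phenols, and the dialkoxy-stabilised benzylic cation is trapped by one of them (5-ring cyclodehydration); C3 is untouched and C2 settles trans to it under thermodynamic control.

Step 8
Reactants: 15 dihydrobenzofuran-4-ol
Product: 16 [(2S,3R)-4-(benzyloxy)-2-[2,4-bis(benzyloxy)phenyl]-6-chloro-2,3-dihydro-1-benzofuran-3-yl]methanol
Conditions: BnBr (1.05 equiv), K2CO3, acetone, 50 °C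
Reagents that add atoms: benzyl bromide, BrCc1ccccc1
Why: Williamson etherification is selective for the phenoxide over the primary alcohol.

Step 9
Reactants: 16 primary alcohol
Product: 18 (2S,3S)-4-(benzyloxy)-2-[2,4-bis(benzyloxy)phenyl]-6-chloro-2,3-dihydro-1-benzofuran-3-carboxylic acid, via aldehyde 17 (not isolated)
Conditions: TEMPO (0.2 equiv), PhI(OAc)2 (2.5 equiv), MeCN/CH2Cl2/H2O, rt
Reagents that add atoms: water, O
Why: Base-free TEMPO oxidation to the acid; the transient 3-formyl compound is already the more stable trans isomer.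

Step 10
Reactants: 19 1-bromo-3,5-dimethoxybenzene
Product: 20 5-bromobenzene-1,3-diol
Conditions: BBr3, CH2Cl2, −78 °C → rt; H2O
Reagents that add atoms: none
Why: Lewis-acid demethylation of aryl methyl ethers.

Step 11
Reactants: 20 5-bromobenzene-1,3-diol
Product: 21 1,3-bis(benzyloxy)-5-bromobenzene
Conditions: BnBr, K2CO3, DMF, rt
Reagents that add atoms: benzyl bromide, BrCc1ccccc1
Why: Williamson etherification.

Step 12
Reactants: 18 lower-unit carboxylic acid; 21 1,3-bis(benzyloxy)-5-bromobenzene (2 equiv)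
Product: 22 (2S,3S)-4-(benzyloxy)-2-[2,4-bis(benzyloxy)phenyl]-3-[3,5-bis(benzyloxy)phenyl]-6-chloro-2,3-dihydro-1-benzofuran
Conditions: Ir[dF(CF3)ppy]2(dtbbpy)PF6 (2 mol %), NiCl2·glyme (10 mol %), 4,4′-di-tert-butyl-2,2′-bipyridine, Cs2CO3, DMF, blue LEDs, rt
Reagents that add atoms: none
Why: Metallaphotoredox decarboxylative arylation; the benzylic C3 radical is arylated on the face anti to the C2 aryl group, so C2 (set trans to the aldol-derived centre in step 7) dictates the trans-(2S,3S) outcome, and the aryl chloride is inert next to the aryl bromide.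

Step 13
Reactants: 22 lower-unit aryl chloride
Product: 23 2-{(2S,3S)-4-(benzyloxy)-2-[2,4-bis(benzyloxy)phenyl]-3-[3,5-bis(benzyloxy)phenyl]-2,3-dihydro-1-benzofuran-6-yl}-4,4,5,5-tetramethyl-1,3,2-dioxaborolane
Conditions: Pd2(dba)3 (2 mol %), XPhos, B2pin2, KOAc, 1,4-dioxane, 100 °C
Reagents that add atoms: bis(pinacolato)diboron, CC1(C)OB(OC1(C)C)B1OC(C)(C)C(C)(C)O1
Why: Miyaura borylation of the unhindered aryl chloride.

Step 14
Reactants: 23 aryl boronate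
Product: 24 (2S,3S)-4-(benzyloxy)-2-[2,4-bis(benzyloxy)phenyl]-3-[3,5-bis(benzyloxy)phenyl]-6-iodo-2,3-dihydro-1-benzofuran
Conditions: CuI (10 mol %), 1,10-phenanthroline, KI, THF/MeOH/H2O, air, 80 °C
Reagents that add atoms: potassium iodide, [K+].[I-]
Why: Copper-catalysed aerobic ipso-iododeboronation occurs only at the C–B carbon, so the electron-rich rings are not iodinated.

Step 15
Reactants: 9 N-(arylacetyl)oxazolidinone; 25 4-(benzyloxy)benzaldehyde
Product: 27 (4S)-4-benzyl-3-{(2S,3S)-3-[4-(benzyloxy)phenyl]-2-[4-chloro-2,6-bis(methoxymethoxy)phenyl]-3-hydroxypropanoyl}-1,3-oxazolidin-2-one, via diethylboron Z-enolate 26 (not isolated)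
Conditions: Et3B (1.2 equiv), TfOH (1.15 equiv), CH2Cl2, rt (gives Et2BOTf); 9, i-Pr2NEt, 0 °C; 25, −78 → 0 °C; then pH 7 buffer, MeOH, H2O2, 0 °C
Reagents that add atoms: none
Why: Second intermolecular Evans syn-aldol, run through the diethylboron Z-enolate from freshly made Et2BOTf; the same auxiliary and closed Zimmerman–Traxler chair give the same (2S,3S) sense needed for the upper unit.

Step 16
Reactants: 27 aldol adduct
Product: 28 (1S,2R)-1-[4-(benzyloxy)phenyl]-2-[4-chloro-2,6-bis(methoxymethoxy)phenyl]propane-1,3-diol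
Conditions: LiBH4, MeOH (1.5 equiv), THF, 0 °C
Reagents that add atoms: none
Why: Reductive removal of the auxiliary as in step 6.

Step 17
Reactants: 28 (1S,2R)-diol
Product: 30 (2S,3R)-2-[4-(benzyloxy)phenyl]-6-chloro-3-(hydroxymethyl)-2,3-dihydro-1-benzofuran-4-ol, via MOM-free tetraol 29 (not isolated)
Conditions: conc. HCl (5 equiv), MeOH/THF, 45 °C
Reagents that add atoms: none
Why: MOM cleavage and phenol capture of the 4-alkoxybenzylic cation close the upper dihydrofuran ring trans, with C3 untouched.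

Step 18
Reactants: 30 dihydrobenzofuran-4-ol
Product: 31 [(2S,3R)-4-(benzyloxy)-2-[4-(benzyloxy)phenyl]-6-chloro-2,3-dihydro-1-benzofuran-3-yl]methanol
Conditions: BnBr (1.05 equiv), K2CO3, acetone, 50 °C
Reagents that add atoms: benzyl bromide, BrCc1ccccc1
Why: Phenol-selective Williamson etherification.

Step 19
Reactants: 31 primary alcohol
Product: 33 (2S,3S)-4-(benzyloxy)-2-[4-(benzyloxy)phenyl]-6-chloro-2,3-dihydro-1-benzofuran-3-carboxylic acid, via aldehyde 32 (not isolated)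
Conditions: TEMPO (0.2 equiv), PhI(OAc)2 (2.5 equiv), MeCN/CH2Cl2/H2O, rt
Reagents that add atoms: water, O
Why: TEMPO oxidation to the acid as in step 9.

Step 20
Reactants: 33 upper-unit carboxylic acid (1.5 equiv); 24 lower-unit aryl iodide
Product: 34 (2S,3S)-4-(benzyloxy)-6-{(2S,3S)-4-(benzyloxy)-2-[4-(benzyloxy)phenyl]-6-chloro-2,3-dihydro-1-benzofuran-3-yl}-2-[2,4-bis(benzyloxy)phenyl]-3-[3,5-bis(benzyloxy)phenyl]-2,3-dihydro-1-benzofuran
Conditions: Ir[dF(CF3)ppy]2(dtbbpy)PF6 (2 mol %), NiCl2·glyme (10 mol %), 4,4′-di-tert-butyl-2,2′-bipyridine, Cs2CO3, DMF, blue LEDs, rt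
Reagents that add atoms: none
Why: The same decarboxylative arylation joins the two units; the aryl iodide reacts in preference to the chloride and the new C3 centre forms trans to the upper C2 aryl (2S,3S).

Step 21
Reactants: 25 4-(benzyloxy)benzaldehyde; 35 bis[(pinacolato)boryl]methane
Product: 37 2-{(E)-2-[4-(benzyloxy)phenyl]ethenyl}-4,4,5,5-tetramethyl-1,3,2-dioxaborolane, via lithiated diboronate 36 (not isolated)
Conditions: LiTMP (lithium 2,2,6,6-tetramethylpiperidide), THF, 0 °C; 25, −78 °C → rt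
Reagents that add atoms: none
Why: Boron–Wittig olefination; addition of the α-boryl carbanion and syn B–O elimination give the E-alkenyl boronate.

Step 22
Reactants: 34 trimer-core aryl chloride; 37 E-styryl boronate (1.5 equiv)
Product: 38 octa-O-benzyl ether of the target (all eight phenols as benzyl ethers, E-alkene, 2S,3S in both units)
Conditions: Pd(OAc)2 (5 mol %), SPhos, K3PO4, toluene/H2O, 90 °C
Reagents that add atoms: none
Why: Suzuki–Miyaura coupling of an unhindered aryl chloride proceeds with retention of the E-alkene geometry; the alkene is introduced only now because the photocatalyst of steps 12 and 20 would isomerise a stilbene.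

Step 23
Reactants: 38 octa-O-benzyl ether
Product: 39 4-[(2S,3S)-3-(3,5-dihydroxyphenyl)-4-hydroxy-6-{(2S,3S)-4-hydroxy-2-(4-hydroxyphenyl)-6-[(E)-2-(4-hydroxyphenyl)ethenyl]-2,3-dihydro-1-benzofuran-3-yl}-2,3-dihydro-1-benzofuran-2-yl]benzene-1,3-diol
Conditions: BCl3 (16 equiv), pentamethylbenzene (24 equiv), CH2Cl2, −78 → −40 °C; MeOH quench
Reagents that add atoms: none
Why: Lewis-acid debenzylation with a non-basic benzyl-cation scavenger spares the alkene; any reversible C2–O ionisation re-closes to the trans rings, so no stereocentre is lost.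

## Compound list
1 | 5-chlorobenzene-1,3-diol | Oc1cc(O)cc(Cl)c1 | starting material
2 | 1-chloro-3,5-bis(methoxymethoxy)benzene | COCOc1cc(Cl)cc(OCOC)c1 | intermediate
3 | [4-chloro-2,6-bis(methoxymethoxy)phenyl]lithium | COCOc1cc(Cl)cc(OCOC)c1[Li] | intermediate (not isolated)
4 | 2-[4-chloro-2,6-bis(methoxymethoxy)phenyl]ethan-1-ol | COCOc1cc(Cl)cc(OCOC)c1CCO | intermediate
5 | [4-chloro-2,6-bis(methoxymethoxy)phenyl]acetaldehyde | COCOc1cc(Cl)cc(OCOC)c1CC=O | intermediate (not isolated)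
6 | [4-chloro-2,6-bis(methoxymethoxy)phenyl]acetic acid | COCOc1cc(Cl)cc(OCOC)c1CC(=O)O | intermediate
7 | (4S)-4-benzyl-1,3-oxazolidin-2-one | O=C1N[C@@H](Cc2ccccc2)CO1 | starting material
8 | [4-chloro-2,6-bis(methoxymethoxy)phenyl]acetic pivalic anhydride | COCOc1cc(Cl)cc(OCOC)c1CC(=O)OC(=O)C(C)(C)C | intermediate (not isolated)
9 | (4S)-4-benzyl-3-{[4-chloro-2,6-bis(methoxymethoxy)phenyl]acetyl}-1,3-oxazolidin-2-one | COCOc1cc(Cl)cc(OCOC)c1CC(=O)N1[C@@H](Cc2ccccc2)COC1=O | intermediate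
10 | 2,4-bis(benzyloxy)benzaldehyde | O=Cc1ccc(OCc2ccccc2)cc1OCc1ccccc1 | starting material
11 | dibutylboron (Z)-enolate of 9 | COCOc1cc(Cl)cc(OCOC)c1/C=C(\OB(CCCC)CCCC)N1[C@@H](Cc2ccccc2)COC1=O | intermediate (not isolated)
12 | (4S)-4-benzyl-3-{(2S,3S)-3-[2,4-bis(benzyloxy)phenyl]-2-[4-chloro-2,6-bis(methoxymethoxy)phenyl]-3-hydroxypropanoyl}-1,3-oxazolidin-2-one | O=C(N1[C@@H](Cc2ccccc2)COC1=O)[C@@H](c1c(OCOC)cc(Cl)cc1OCOC)[C@H](O)c1ccc(OCc2ccccc2)cc1OCc1ccccc1 | intermediate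
13 | (1S,2R)-1-[2,4-bis(benzyloxy)phenyl]-2-[4-chloro-2,6-bis(methoxymethoxy)phenyl]propane-1,3-diol | OC[C@@H](c1c(OCOC)cc(Cl)cc1OCOC)[C@H](O)c1ccc(OCc2ccccc2)cc1OCc1ccccc1 | intermediate
14 | (1S,2R)-1-[2,4-bis(benzyloxy)phenyl]-2-(4-chloro-2,6-dihydroxyphenyl)propane-1,3-diol | OC[C@@H](c1c(O)cc(Cl)cc1O)[C@H](O)c1ccc(OCc2ccccc2)cc1OCc1ccccc1 | intermediate (not isolated)
15 | (2S,3R)-2-[2,4-bis(benzyloxy)phenyl]-6-chloro-3-(hydroxymethyl)-2,3-dihydro-1-benzofuran-4-ol | Clc1cc(O)c2c(c1)O[C@H](c1ccc(OCc3ccccc3)cc1OCc1ccccc1)[C@H]2CO | intermediate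
16 | [(2S,3R)-4-(benzyloxy)-2-[2,4-bis(benzyloxy)phenyl]-6-chloro-2,3-dihydro-1-benzofuran-3-yl]methanol | Clc1cc(OCc2ccccc2)c2c(c1)O[C@H](c1ccc(OCc3ccccc3)cc1OCc1ccccc1)[C@H]2CO | intermediate
17 | (2S,3S)-4-(benzyloxy)-2-[2,4-bis(benzyloxy)phenyl]-6-chloro-2,3-dihydro-1-benzofuran-3-carbaldehyde | Clc1cc(OCc2ccccc2)c2c(c1)O[C@H](c1ccc(OCc3ccccc3)cc1OCc1ccccc1)[C@H]2C=O | intermediate (not isolated)
18 | (2S,3S)-4-(benzyloxy)-2-[2,4-bis(benzyloxy)phenyl]-6-chloro-2,3-dihydro-1-benzofuran-3-carboxylic acid | Clc1cc(OCc2ccccc2)c2c(c1)O[C@H](c1ccc(OCc3ccccc3)cc1OCc1ccccc1)[C@H]2C(=O)O | intermediate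
19 | 1-bromo-3,5-dimethoxybenzene | COc1cc(Br)cc(OC)c1 | starting material
20 | 5-bromobenzene-1,3-diol | Oc1cc(O)cc(Br)c1 | intermediate
21 | 1,3-bis(benzyloxy)-5-bromobenzene | Brc1cc(OCc2ccccc2)cc(OCc2ccccc2)c1 | intermediate
22 | (2S,3S)-4-(benzyloxy)-2-[2,4-bis(benzyloxy)phenyl]-3-[3,5-bis(benzyloxy)phenyl]-6-chloro-2,3-dihydro-1-benzofuran | Clc1cc(OCc2ccccc2)c2c(c1)O[C@H](c1ccc(OCc3ccccc3)cc1OCc1ccccc1)[C@H]2c1cc(OCc2ccccc2)cc(OCc2ccccc2)c1 | intermediate
23 | 2-{(2S,3S)-4-(benzyloxy)-2-[2,4-bis(benzyloxy)phenyl]-3-[3,5-bis(benzyloxy)phenyl]-2,3-dihydro-1-benzofuran-6-yl}-4,4,5,5-tetramethyl-1,3,2-dioxaborolane | CC1(C)OB(OC1(C)C)c1cc(OCc2ccccc2)c2c(c1)O[C@H](c1ccc(OCc3ccccc3)cc1OCc1ccccc1)[C@H]2c1cc(OCc2ccccc2)cc(OCc2ccccc2)c1 | intermediate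
24 | (2S,3S)-4-(benzyloxy)-2-[2,4-bis(benzyloxy)phenyl]-3-[3,5-bis(benzyloxy)phenyl]-6-iodo-2,3-dihydro-1-benzofuran | Ic1cc(OCc2ccccc2)c2c(c1)O[C@H](c1ccc(OCc3ccccc3)cc1OCc1ccccc1)[C@H]2c1cc(OCc2ccccc2)cc(OCc2ccccc2)c1 | intermediate
25 | 4-(benzyloxy)benzaldehyde | O=Cc1ccc(OCc2ccccc2)cc1 | starting material
26 | diethylboron (Z)-enolate of 9 | COCOc1cc(Cl)cc(OCOC)c1/C=C(\OB(CC)CC)N1[C@@H](Cc2ccccc2)COC1=O | intermediate (not isolated)
27 | (4S)-4-benzyl-3-{(2S,3S)-3-[4-(benzyloxy)phenyl]-2-[4-chloro-2,6-bis(methoxymethoxy)phenyl]-3-hydroxypropanoyl}-1,3-oxazolidin-2-one | O=C(N1[C@@H](Cc2ccccc2)COC1=O)[C@@H](c1c(OCOC)cc(Cl)cc1OCOC)[C@H](O)c1ccc(OCc2ccccc2)cc1 | intermediate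
28 | (1S,2R)-1-[4-(benzyloxy)phenyl]-2-[4-chloro-2,6-bis(methoxymethoxy)phenyl]propane-1,3-diol | OC[C@@H](c1c(OCOC)cc(Cl)cc1OCOC)[C@H](O)c1ccc(OCc2ccccc2)cc1 | intermediate
29 | (1S,2R)-1-[4-(benzyloxy)phenyl]-2-(4-chloro-2,6-dihydroxyphenyl)propane-1,3-diol | OC[C@@H](c1c(O)cc(Cl)cc1O)[C@H](O)c1ccc(OCc2ccccc2)cc1 | intermediate (not isolated)
30 | (2S,3R)-2-[4-(benzyloxy)phenyl]-6-chloro-3-(hydroxymethyl)-2,3-dihydro-1-benzofuran-4-ol | Clc1cc(O)c2c(c1)O[C@H](c1ccc(OCc3ccccc3)cc1)[C@H]2CO | intermediate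
31 | [(2S,3R)-4-(benzyloxy)-2-[4-(benzyloxy)phenyl]-6-chloro-2,3-dihydro-1-benzofuran-3-yl]methanol | Clc1cc(OCc2ccccc2)c2c(c1)O[C@H](c1ccc(OCc3ccccc3)cc1)[C@H]2CO | intermediate
32 | (2S,3S)-4-(benzyloxy)-2-[4-(benzyloxy)phenyl]-6-chloro-2,3-dihydro-1-benzofuran-3-carbaldehyde | Clc1cc(OCc2ccccc2)c2c(c1)O[C@H](c1ccc(OCc3ccccc3)cc1)[C@H]2C=O | intermediate (not isolated)
33 | (2S,3S)-4-(benzyloxy)-2-[4-(benzyloxy)phenyl]-6-chloro-2,3-dihydro-1-benzofuran-3-carboxylic acid | Clc1cc(OCc2ccccc2)c2c(c1)O[C@H](c1ccc(OCc3ccccc3)cc1)[C@H]2C(=O)O | intermediate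
34 | (2S,3S)-4-(benzyloxy)-6-{(2S,3S)-4-(benzyloxy)-2-[4-(benzyloxy)phenyl]-6-chloro-2,3-dihydro-1-benzofuran-3-yl}-2-[2,4-bis(benzyloxy)phenyl]-3-[3,5-bis(benzyloxy)phenyl]-2,3-dihydro-1-benzofuran | Clc1cc(OCc2ccccc2)c2c(c1)O[C@H](c1ccc(OCc3ccccc3)cc1)[C@H]2c1cc(OCc2ccccc2)c2c(c1)O[C@H](c1ccc(OCc3ccccc3)cc1OCc1ccccc1)[C@H]2c1cc(OCc2ccccc2)cc(OCc2ccccc2)c1 | intermediate
35 | bis[(pinacolato)boryl]methane | CC1(C)OB(CB2OC(C)(C)C(C)(C)O2)OC1(C)C | starting material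
36 | lithio-bis[(pinacolato)boryl]methane | [Li]C(B1OC(C)(C)C(C)(C)O1)B1OC(C)(C)C(C)(C)O1 | intermediate (not isolated)
37 | 2-{(E)-2-[4-(benzyloxy)phenyl]ethenyl}-4,4,5,5-tetramethyl-1,3,2-dioxaborolane | CC1(C)OB(/C=C/c2ccc(OCc3ccccc3)cc2)OC1(C)C | intermediate
38 | octa-O-benzyl ether of 39 (E-alkene, 2S,3S in both units) | C(c1ccccc1)Oc1ccc(/C=C/c2cc(OCc3ccccc3)c3c(c2)O[C@H](c2ccc(OCc4ccccc4)cc2)[C@H]3c2cc(OCc3ccccc3)c3c(c2)O[C@H](c2ccc(OCc4ccccc4)cc2OCc2ccccc2)[C@H]3c2cc(OCc3ccccc3)cc(OCc3ccccc3)c2)cc1 | intermediate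
39 | 4-[(2S,3S)-3-(3,5-dihydroxyphenyl)-4-hydroxy-6-{(2S,3S)-4-hydroxy-2-(4-hydroxyphenyl)-6-[(E)-2-(4-hydroxyphenyl)ethenyl]-2,3-dihydro-1-benzofuran-3-yl}-2,3-dihydro-1-benzofuran-2-yl]benzene-1,3-diol | Oc1ccc(/C=C/c2cc(O)c3c(c2)O[C@H](c2ccc(O)cc2)[C@H]3c2cc(O)c3c(c2)O[C@H](c2ccc(O)cc2O)[C@H]3c2cc(O)cc(O)c2)cc1 | target

## Count and risks
Total steps: 23. Longest linear sequence: 15 steps (1–9, 12–14, 20, 22, 23).

Steps most likely to fail:

Step 12. The hindered benzylic C3 radical may dimerise, lose CO2 to give the C3–H compound, or couple with poor trans selectivity. Fallback, setting out from 18 and 21 and returning at 22: 18 is esterified with N-hydroxyphthalimide (DIC, DMAP, CH2Cl2) to 1,3-dioxoisoindolin-2-yl (2S,3S)-4-(benzyloxy)-2-[2,4-bis(benzyloxy)phenyl]-6-chloro-2,3-dihydro-1-benzofuran-3-carboxylate F1. 21 is converted by Br/Mg exchange (i-PrMgCl·LiCl, THF) and ZnCl2 into [3,5-bis(benzyloxy)phenyl]zinc chloride F2. Thermal nickel catalysis (NiCl2·glyme, 4,4′-di-tert-butyl-2,2′-bipyridine, THF/DMF, rt) then joins the redox-active ester and the arylzinc nucleophile to give 22 without light or a carboxylate oxidation.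

Step 20. This is the same bond type between two large, valuable partners, so a low yield is costly. Fallback, setting out from 33 and 23 and returning at 34: 33 is converted (N-hydroxytetrachlorophthalimide, DIC) into 4,5,6,7-tetrachloro-1,3-dioxoisoindolin-2-yl (2S,3S)-4-(benzyloxy)-2-[4-(benzyloxy)phenyl]-6-chloro-2,3-dihydro-1-benzofuran-3-carboxylate F3. Boronate 23 is cleaved (NaIO4, NH4OAc, acetone/H2O; the released pinacol is oxidised to acetone by the periodate) to {(2S,3S)-4-(benzyloxy)-2-[2,4-bis(benzyloxy)phenyl]-3-[3,5-bis(benzyloxy)phenyl]-2,3-dihydro-1-benzofuran-6-yl}boronic acid F4. A nickel-catalysed decarboxylative Suzuki-type coupling (NiCl2·6H2O, bathophenanthroline, Et3N, dioxane/DMF, 75 °C; excess F4 recovered) gives 34 and makes step 14 unnecessary.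

Step 23. Eight benzyl cations are released next to an electron-rich stilbene, so alkene alkylation or oligomerisation is possible. Fallback, setting out from 34 and returning at 39: the benzyl groups are removed before the alkene exists (BCl3, pentamethylbenzene, CH2Cl2, −78 °C) to give 4-[(2S,3S)-6-{(2S,3S)-6-chloro-4-hydroxy-2-(4-hydroxyphenyl)-2,3-dihydro-1-benzofuran-3-yl}-3-(3,5-dihydroxyphenyl)-4-hydroxy-2,3-dihydro-1-benzofuran-2-yl]benzene-1,3-diol F5. Peracetylation (Ac2O, pyridine) gives the heptaacetate of F5 F6. A Heck reaction with commercial 4-acetoxystyrene (Pd2(dba)3, P(t-Bu)3·HBF4, Cy2NMe, dioxane, 100 °C) gives the octaacetate of 39 F7, and mild methanolysis (K2CO3, MeOH, 0 °C, degassed) releases 39.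

## Further compounds
F1 | step 12 | 1,3-dioxoisoindolin-2-yl (2S,3S)-4-(benzyloxy)-2-[2,4-bis(benzyloxy)phenyl]-6-chloro-2,3-dihydro-1-benzofuran-3-carboxylate | Clc1cc(OCc2ccccc2)c2c(c1)O[C@H](c1ccc(OCc3ccccc3)cc1OCc1ccccc1)[C@H]2C(=O)ON1C(=O)c2ccccc2C1=O
F2 | step 12 | [3,5-bis(benzyloxy)phenyl]zinc chloride | Cl[Zn]c1cc(OCc2ccccc2)cc(OCc2ccccc2)c1
F3 | step 20 | 4,5,6,7-tetrachloro-1,3-dioxoisoindolin-2-yl (2S,3S)-4-(benzyloxy)-2-[4-(benzyloxy)phenyl]-6-chloro-2,3-dihydro-1-benzofuran-3-carboxylate | Clc1cc(OCc2ccccc2)c2c(c1)O[C@H](c1ccc(OCc3ccccc3)cc1)[C@H]2C(=O)ON1C(=O)c2c(Cl)c(Cl)c(Cl)c(Cl)c2C1=O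
F4 | step 20 | {(2S,3S)-4-(benzyloxy)-2-[2,4-bis(benzyloxy)phenyl]-3-[3,5-bis(benzyloxy)phenyl]-2,3-dihydro-1-benzofuran-6-yl}boronic acid | OB(O)c1cc(OCc2ccccc2)c2c(c1)O[C@H](c1ccc(OCc3ccccc3)cc1OCc1ccccc1)[C@H]2c1cc(OCc2ccccc2)cc(OCc2ccccc2)c1
F5 | step 23 | 4-[(2S,3S)-6-{(2S,3S)-6-chloro-4-hydroxy-2-(4-hydroxyphenyl)-2,3-dihydro-1-benzofuran-3-yl}-3-(3,5-dihydroxyphenyl)-4-hydroxy-2,3-dihydro-1-benzofuran-2-yl]benzene-1,3-diol | Clc1cc(O)c2c(c1)O[C@H](c1ccc(O)cc1)[C@H]2c1cc(O)c2c(c1)O[C@H](c1ccc(O)cc1O)[C@H]2c1cc(O)cc(O)c1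
F6 | step 23 | heptaacetate of F5 | Clc1cc(OC(C)=O)c2c(c1)O[C@H](c1ccc(OC(C)=O)cc1)[C@H]2c1cc(OC(C)=O)c2c(c1)O[C@H](c1ccc(OC(C)=O)cc1OC(C)=O)[C@H]2c1cc(OC(C)=O)cc(OC(C)=O)c1
F7 | step 23 | octaacetate of 39 | CC(=O)Oc1ccc(/C=C/c2cc(OC(C)=O)c3c(c2)O[C@H](c2ccc(OC(C)=O)cc2)[C@H]3c2cc(OC(C)=O)c3c(c2)O[C@H](c2ccc(OC(C)=O)cc2OC(C)=O)[C@H]3c2cc(OC(C)=O)cc(OC(C)=O)c2)cc1
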